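Monday's run and Thursday's run, both at 25 °C, differ 3.12-fold in c(first nucleophile). Yet after 15.0 h they have lost 7.50% and 8.70% of their starting material, a ratio of 1.16, less than that factor. So I read a first-order step into an intermediate as the rate-limiting step, and I take the target's share as a contest for that intermediate, with the second nucleophile as the rival.

| flask | starting material | first nucleophile | second nucleophile | temperature | remark | time |
|---|---|---|---|---|---|---|
| Monday's | 0.20 M | 1.2 equiv | 0.60 equiv | 25 °C | run made earlier |  |
| Saturday's | 0.20 M | 5 equiv | 0.60 equiv | 50 °C | run made earlier |  |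
| Thursday's | 0.30 M | 2.5 equiv | 0.60 equiv | 25 °C | run made earlier |  |
| spring | 0.20 M | 2.50 equiv | 0.600 equiv | 50 °C |  | 8.0 h |
| winter | 0.20 M | 2.50 equiv | 0.600 equiv | 30 °C |  | 8.0 h |
| summer | 0.20 M | 2.50 equiv | 0.600 equiv | 70 °C |  | 8.0 h |

- Monday's (time / h: target / %, starting material / %): 1.33: 0.1, 98.7; 2.50: 0.5, 98.8; 5.00: 1.0, 97.5; 8.00: 1.8, 95.8; 15.0: 3.5, 92.5
- Saturday's (time / h: target / %, starting material / %): 1.00: 8.2, 89.5; 2.00: 15.2, 78.4; 3.00: 21.4, 68.3; 4.00: 27.0, 60.5; 5.00: 32.8, 53.6
- Thursday's (time / h: target / %, starting material / %): 3.00: 1.2, 98.4; 6.00: 2.1, 96.9; 10.0: 3.1, 95.7; 15.0: 4.3, 91.3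

(scatter of a reading: 0.5 percentage points)



1. the flask that comes out highest in amount of target, in percent of the starting material charged, or "all alike" when all lie within 1.5 percentage points (spring / winter / summer / all alike)
2. target at the end, in percent of the starting material charged, spring
3. target at the end, in percent of the starting material charged, winter
4. target at the end, in percent of the starting material charged, summer

Saturday's last reading gives target over starting material lost, a share of 0.707. Setting that share equal to c(first nucleophile)/(c(first nucleophile) + ρ·c(second nucleophile)) at the charges gives ρ = 3.46. But the charges hold at the start, whereas in my reckoning each 1.00 equiv of starting material converted spends that much nucleophile, divided according to the share. So I put the share back in, use mid-run amounts, and get 3.77. That is the capture ratio, the rate at which the second nucleophile takes the intermediate over that of the first at equal concentration, a selectivity factor. Is it safe at other temperatures? Monday's last reading gives 2.29 and Thursday's 4.26, on either side of it, so I see no drift through the scatter and keep one value.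

Saturday's loss gives 0.125 h⁻¹, so I expect spring to convert 63.1%. The charges give a share of 0.525. Going round once with mid-run amounts, 2.33 equiv and 0.450 equiv, raises it to 0.579, so I reckon spring at 36.5%. The two cool runs average 0.00563 h⁻¹. Taking a constant factor per degree, I expect winter to convert 8.03%, less than spring, so the first share serves and I reckon winter at 4.22%. Summer's half-life comes to 0.466 h, far shorter than 8.0 h, so I count full conversion, and the round gives 62.1%. My doubt is that the last reading of Saturday's run stands at 46.4% conversion, more than in the two cool runs, and this figure counts the target as intact.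

The forecast names summer, with spring 36% (28% to 43%), winter 4.5% (3% to 7%) and summer 75% (60% to 88%), reasoning for summer that “conversion is complete, so selectivity sets the yield”. My summer figure is lower, at 62.1%.

The flasks give spring 35.3%, winter 4.63% and summer 51.3%, so summer is highest.

    starting material → intermediate (k = 3.10 × 10⁻⁴ s⁻¹, Ea = 102 kJ mol⁻¹)
    first nucleophile + intermediate → target (k = 0.0690 M⁻¹ s⁻¹, Ea = 51.0 kJ mol⁻¹)
    second nucleophile + intermediate → other capture product (k = 0.250 M⁻¹ s⁻¹, Ea = 58.0 kJ mol⁻¹)
    starting material + target → side product (k = 1.30 × 10⁻⁴ M⁻¹ s⁻¹, Ea = 87.0 kJ mol⁻¹)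
    second nucleophile + target → over-reaction product (k = 1.20 × 10⁻⁴ M⁻¹ s⁻¹, Ea = 65.0 kJ mol⁻¹)
    (constants at 70 °C)

Summer's target stands below both figures, down from 53.9% at 4.00 h, with 6.85% of over-reaction product in that flask at 8.00 h. Spring's target over its lost starting material is 0.558. The neighbouring flask is spring with 0.620 equiv of first nucleophile. With the same capture ratio its share from the charges is 0.215, and the round, at 0.552 equiv and 0.352 equiv, gives 0.294, hence 18.6% of target. That flask holds 18.8% of target beside 41.9% of other capture product.

The runs were generated by integration on assumed constants; noise was put on by code.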